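The trans-decalin core (ring A: C4a, C5, C6, C7, C8, C8a; ring B: C1, C2, C3, C4, C4a, C8a) is opened at the ring-fusion bond C4a–C8a and at C1–C2. Both bonds form in one aluminium-promoted intramolecular Diels–Alder reaction of a linear (2E,8E,10E)-trienal: the 2-methyl-enal supplies C8a and quaternary C1 (its formyl carbon becomes the CH2OAr carbon), the (E,E)-diene supplies C4a–C4–C3–C2. The step exploits the four contiguous stereocentres of ring B (C1, C2, C4a, C8a) and closes both rings; a syn aldol stereodiad on the tether (C5 methyl, C6 silyloxy, later the ketone) directs the diene face. Isofraxidin is attached late to the neopentyl alcohol.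

Key step: step 8

Remark: locants refer to the decahydronaphthalene core of the target (C1: CH3 and CH2OAr; C2: CH3; C4a: CH3; C5: CH3; C6: C=O; C8a: H). Compounds 1, 2 and 16 and all named reagents are taken as commercial.

Step 1
Reactants: 1 (R)-4-benzyl-3-propanoyl-1,3-oxazolidin-2-one; 2 pent-4-enal
Product: 4 (R)-4-benzyl-3-[(2R,3S)-3-hydroxy-2-methylhept-6-enoyl]-1,3-oxazolidin-2-one, via boron enolate 3 (not isolated)
Conditions: Bu2BOTf, iPr2NEt, CH2Cl2, 0 °C; 2, −78 → 0 °C; H2O2, MeOH, pH 7 buffer, 0 °C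
Reagents that add atoms: none
Why: Evans syn-aldol reaction, in which the (Z)-boron enolate 3 adds through a closed chair (Zimmerman–Traxler) transition state on the enolate face away from the benzyl group and so should set the (2R,3S) syn stereodiad (later C5 and C6).

Step 2
Reactants: 4 (R)-4-benzyl-3-[(2R,3S)-3-hydroxy-2-methylhept-6-enoyl]-1,3-oxazolidin-2-one
Product: 5 (2R,3S)-3-hydroxy-N-methoxy-N,2-dimethylhept-6-enamide
Conditions: MeNH(OMe)·HCl, AlMe3, CH2Cl2, −15 °C → rt
Reagents that add atoms: N,O-dimethylhydroxylamine hydrochloride, CNOC.Cl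
Why: Weinreb amide formation by aluminium-amide transamidation, assisted by the free β-hydroxyl, should release the auxiliary without touching the α-stereocentre.

Step 3
Reactants: 5 (2R,3S)-3-hydroxy-N-methoxy-N,2-dimethylhept-6-enamide
Product: 6 (2R,3S)-N-methoxy-N,2-dimethyl-3-(triethylsilyloxy)hept-6-enamide
Conditions: Et3SiCl, imidazole, DMF, 0 °C → rt
Reagents that add atoms: chlorotriethylsilane, CC[Si](Cl)(CC)CC
Why: Silyl ether protection of the secondary alcohol; the TES group should survive the organoaluminium and Lewis-acid steps and is removed at the end.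

Step 4
Reactants: 6 (2R,3S)-N-methoxy-N,2-dimethyl-3-(triethylsilyloxy)hept-6-enamide
Product: 8 (3S,4S)-3-methyl-4-(triethylsilyloxy)oct-7-en-1-yne, via aldehyde 7 (not isolated)
Conditions: DIBAL-H, THF, −78 °C; MeOH; then K2CO3, dimethyl (1-diazo-2-oxopropyl)phosphonate, MeOH, 0 °C → rt
Reagents that add atoms: dimethyl (1-diazo-2-oxopropyl)phosphonate, COP(=O)(OC)C(=[N+]=[N-])C(C)=O
Why: Weinreb amide reduction stops at the chelated hemiaminal, and the liberated aldehyde 7 should undergo Seyferth–Gilbert homologation (Ohira–Bestmann reagent) under carbonate conditions mild enough to keep the α-methyl centre.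

Step 5
Reactants: 8 (3S,4S)-3-methyl-4-(triethylsilyloxy)oct-7-en-1-yne
Product: 10 (1E,3S,4S)-1-iodo-2,3-dimethyl-4-(triethylsilyloxy)octa-1,7-diene, via alkenylalane 9 (not isolated)
Conditions: AlMe3, Cp2ZrCl2 (cat.), H2O (1.5 equiv), CH2Cl2, −20 °C; I2, THF, −20 → 0 °C
Reagents that add atoms: trimethylaluminium, C[Al](C)C; iodine, [I][I]
Why: Negishi zirconium-catalysed carboalumination adds CH3–Al syn across the terminal alkyne with aluminium at the terminus, and iodinolysis with retention should give the (E)-trisubstituted alkenyl iodide, the monosubstituted alkene reacting far more slowly.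

Step 6
Reactants: 10 (1E,3S,4S)-1-iodo-2,3-dimethyl-4-(triethylsilyloxy)octa-1,7-diene
Product: 11 (2E,6S,7S,8E)-9-iodo-2,7,8-trimethyl-6-(triethylsilyloxy)nona-2,8-dienal
Conditions: methacrolein (10 equiv), second-generation Hoveyda–Grubbs catalyst (5 mol %), CH2Cl2, 40 °C
Reagents that add atoms: methacrolein, CC(=C)C=O
Why: Olefin cross-metathesis of the terminal alkene with excess methacrolein should give the thermodynamically favoured (E)-2-methyl-2-enal, while the hindered trisubstituted alkenyl iodide should not engage the ruthenium carbene.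

Step 7
Reactants: 11 (2E,6S,7S,8E)-9-iodo-2,7,8-trimethyl-6-(triethylsilyloxy)nona-2,8-dienal
Product: 12 (2E,6S,7S,8E,10E)-2,7,8-trimethyl-6-(triethylsilyloxy)dodeca-2,8,10-trienal
Conditions: (E)-prop-1-enylboronic acid pinacol ester, Pd(PPh3)4 (5 mol %), Cs2CO3, THF/H2O, rt
Reagents that add atoms: (E)-prop-1-enylboronic acid pinacol ester, C/C=C/B1OC(C)(C)C(C)(C)O1
Why: Suzuki–Miyaura coupling proceeds with retention at both alkenyl partners and should give the (8E,10E)-diene, the enal tolerating the mild aqueous base at room temperature.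

Step 8
Reactants: 12 (2E,6S,7S,8E,10E)-2,7,8-trimethyl-6-(triethylsilyloxy)dodeca-2,8,10-trienal
Product: 13 (1S,2S,4aR,5S,6S,8aS)-1,2,4a,5-tetramethyl-6-(triethylsilyloxy)-1,2,4a,5,6,7,8,8a-octahydronaphthalene-1-carbaldehyde
Conditions: Me2AlCl (1.2 equiv), CH2Cl2, −78 → −20 °C
Reagents that add atoms: none
Why: Intramolecular Diels–Alder reaction of the type 1 (fused) kind, closest to the known Lewis-acid-promoted cyclisations of (E)-enal-terminated 1,7,9-decatrienes to trans-decalins: Me2AlCl binds the formyl oxygen and the enal β-carbon (future C8a) bonds to the tether-bearing diene terminus (future C4a) while the α-carbon (future C1) bonds to the methyl-bearing terminus (future C2) in one concerted, asynchronous [4+2] event. Ring B is closed by the cycloaddition itself as a six-membered ring across C1–C2 and C4a–C8a, and ring A is closed by the C4a–C8a bond through the four-carbon tether (C5–C8) as a six-membered ring in a chair-like fused mode. The (2E)-enal fixes C8a-H cis to the C1 formyl group, the (8E,10E)-diene fixes the C4a methyl cis to C2-H, and the endo transition state (formyl under the diene, tether anti) fixes the C1 formyl cis to the C2 methyl and the C4a methyl trans to C8a-H, so C1, C2, C4a and C8a are set together. The absolute sense is relayed from the syn C5/C6 stereodiad, because only one diene face lets the chair tether carry both the C5 methyl and the C6 silyloxy group equatorial, whereas the other face puts both axial with the silyloxy group syn-axial to the C4a methyl. The step needs endo over exo selectivity, secured by aluminium activation of the (E)-enal, and diene-face selectivity, secured by the two equatorial tether substituents; the hindered 1,1-disubstituted diene terminus is offset by intramolecularity and Lewis-acid activation.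

Step 9
Reactants: 13 (1S,2S,4aR,5S,6S,8aS)-1,2,4a,5-tetramethyl-6-(triethylsilyloxy)-1,2,4a,5,6,7,8,8a-octahydronaphthalene-1-carbaldehyde
Product: 14 [(1S,2S,4aR,5S,6S,8aS)-1,2,4a,5-tetramethyl-6-(triethylsilyloxy)-1,2,4a,5,6,7,8,8a-octahydronaphthalen-1-yl]methanol
Conditions: NaBH4, MeOH/THF, 0 °C → rt
Reagents that add atoms: none
Why: Borohydride reduction of the neopentyl aldehyde; no stereocentre is involved and the silyl ether and ring alkene are inert.

Step 10
Reactants: 14 [(1S,2S,4aR,5S,6S,8aS)-1,2,4a,5-tetramethyl-6-(triethylsilyloxy)-1,2,4a,5,6,7,8,8a-octahydronaphthalen-1-yl]methanol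
Product: 15 [(1S,2S,4aR,5S,6S,8aS)-1,2,4a,5-tetramethyl-6-(triethylsilyloxy)decahydronaphthalen-1-yl]methanol
Conditions: H2 (1 atm), [Ir(cod)(PCy3)(py)]PF6 (5 mol %), CH2Cl2, rt
Reagents that add atoms: none
Why: Homogeneous iridium-catalysed hydrogenation should reduce the hindered cis-disubstituted C3=C4 alkene without the double-bond migration toward C2 that heterogeneous palladium could cause; no new stereocentre is formed.

Step 11
Reactants: 15 [(1S,2S,4aR,5S,6S,8aS)-1,2,4a,5-tetramethyl-6-(triethylsilyloxy)decahydronaphthalen-1-yl]methanol; 16 isofraxidin (7-hydroxy-6,8-dimethoxy-2H-chromen-2-one)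
Product: 18 6,8-dimethoxy-7-{[(1S,2S,4aR,5S,6S,8aS)-1,2,4a,5-tetramethyl-6-(triethylsilyloxy)decahydronaphthalen-1-yl]methoxy}-2H-chromen-2-one, via triflate 17 (not isolated)
Conditions: Tf2O, 2,6-lutidine, CH2Cl2, −78 → −20 °C; solvent exchange; 16, Cs2CO3, MeCN, 60 °C
Reagents that add atoms: none
Why: Williamson ether synthesis through the primary triflate, the smallest and most reactive leaving group for SN2 at a neopentyl carbon; β-elimination is impossible at quaternary C1 and the acidic coumarin phenol is fully ionised as its caesium salt.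

Step 12
Reactants: 18 6,8-dimethoxy-7-{[(1S,2S,4aR,5S,6S,8aS)-1,2,4a,5-tetramethyl-6-(triethylsilyloxy)decahydronaphthalen-1-yl]methoxy}-2H-chromen-2-one
Product: 20 6,8-dimethoxy-7-{[(1S,2S,4aR,5S,8aS)-1,2,4a,5-tetramethyl-6-oxodecahydronaphthalen-1-yl]methoxy}-2H-chromen-2-one, via alcohol 19 (not isolated)
Conditions: HF·pyridine, THF, 0 °C → rt; then Dess–Martin periodinane, CH2Cl2, rt
Reagents that add atoms: none
Why: Fluoride-mediated desilylation followed by Dess–Martin oxidation of the secondary alcohol 19 should give the C6 ketone; the C5 methyl is already equatorial, the thermodynamically favoured epimer, so enolisation cannot erode it.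

Compound list
1 | (R)-4-benzyl-3-propanoyl-1,3-oxazolidin-2-one | CCC(=O)N1C(=O)OC[C@H]1Cc1ccccc1 | starting material
2 | pent-4-enal | C=CCCC=O | starting material
3 | (R)-4-benzyl-3-[(1Z)-1-(dibutylboranyloxy)prop-1-en-1-yl]-1,3-oxazolidin-2-one (boron enolate) | C/C=C(\OB(CCCC)CCCC)N1C(=O)OC[C@H]1Cc1ccccc1 | intermediate
4 | (R)-4-benzyl-3-[(2R,3S)-3-hydroxy-2-methylhept-6-enoyl]-1,3-oxazolidin-2-one | C=CCC[C@H](O)[C@@H](C)C(=O)N1C(=O)OC[C@H]1Cc1ccccc1 | intermediate
5 | (2R,3S)-3-hydroxy-N-methoxy-N,2-dimethylhept-6-enamide | C=CCC[C@H](O)[C@@H](C)C(=O)N(C)OC | intermediate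
6 | (2R,3S)-N-methoxy-N,2-dimethyl-3-(triethylsilyloxy)hept-6-enamide | C=CCC[C@H](O[Si](CC)(CC)CC)[C@@H](C)C(=O)N(C)OC | intermediate
7 | (2R,3S)-2-methyl-3-(triethylsilyloxy)hept-6-enal | C=CCC[C@H](O[Si](CC)(CC)CC)[C@@H](C)C=O | intermediate
8 | (3S,4S)-3-methyl-4-(triethylsilyloxy)oct-7-en-1-yne | C=CCC[C@H](O[Si](CC)(CC)CC)[C@@H](C)C#C | intermediate
9 | dimethyl[(1E,3S,4S)-2,3-dimethyl-4-(triethylsilyloxy)octa-1,7-dien-1-yl]alumane | C=CCC[C@H](O[Si](CC)(CC)CC)[C@@H](C)/C(C)=C/[Al](C)C | intermediate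
10 | (1E,3S,4S)-1-iodo-2,3-dimethyl-4-(triethylsilyloxy)octa-1,7-diene | C=CCC[C@H](O[Si](CC)(CC)CC)[C@@H](C)/C(C)=C/I | intermediate
11 | (2E,6S,7S,8E)-9-iodo-2,7,8-trimethyl-6-(triethylsilyloxy)nona-2,8-dienal | O=C/C(C)=C/CC[C@H](O[Si](CC)(CC)CC)[C@@H](C)/C(C)=C/I | intermediate
12 | (2E,6S,7S,8E,10E)-2,7,8-trimethyl-6-(triethylsilyloxy)dodeca-2,8,10-trienal | O=C/C(C)=C/CC[C@H](O[Si](CC)(CC)CC)[C@@H](C)/C(C)=C/C=C/C | intermediate
13 | (1S,2S,4aR,5S,6S,8aS)-1,2,4a,5-tetramethyl-6-(triethylsilyloxy)-1,2,4a,5,6,7,8,8a-octahydronaphthalene-1-carbaldehyde | O=C[C@]1(C)[C@H]2CC[C@H](O[Si](CC)(CC)CC)[C@@H](C)[C@]2(C)C=C[C@@H]1C | intermediate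
14 | [(1S,2S,4aR,5S,6S,8aS)-1,2,4a,5-tetramethyl-6-(triethylsilyloxy)-1,2,4a,5,6,7,8,8a-octahydronaphthalen-1-yl]methanol | OC[C@]1(C)[C@H]2CC[C@H](O[Si](CC)(CC)CC)[C@@H](C)[C@]2(C)C=C[C@@H]1C | intermediate
15 | [(1S,2S,4aR,5S,6S,8aS)-1,2,4a,5-tetramethyl-6-(triethylsilyloxy)decahydronaphthalen-1-yl]methanol | OC[C@]1(C)[C@H]2CC[C@H](O[Si](CC)(CC)CC)[C@@H](C)[C@]2(C)CC[C@@H]1C | intermediate
16 | isofraxidin (7-hydroxy-6,8-dimethoxy-2H-chromen-2-one) | COc1cc2ccc(=O)oc2c(OC)c1O | starting material
17 | [(1S,2S,4aR,5S,6S,8aS)-1,2,4a,5-tetramethyl-6-(triethylsilyloxy)decahydronaphthalen-1-yl]methyl trifluoromethanesulfonate | O=S(=O)(OC[C@]1(C)[C@H]2CC[C@H](O[Si](CC)(CC)CC)[C@@H](C)[C@]2(C)CC[C@@H]1C)C(F)(F)F | intermediate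
18 | 6,8-dimethoxy-7-{[(1S,2S,4aR,5S,6S,8aS)-1,2,4a,5-tetramethyl-6-(triethylsilyloxy)decahydronaphthalen-1-yl]methoxy}-2H-chromen-2-one | COc1cc2ccc(=O)oc2c(OC)c1OC[C@]1(C)[C@H]2CC[C@H](O[Si](CC)(CC)CC)[C@@H](C)[C@]2(C)CC[C@@H]1C | intermediate
19 | 7-{[(1S,2S,4aR,5S,6S,8aS)-6-hydroxy-1,2,4a,5-tetramethyldecahydronaphthalen-1-yl]methoxy}-6,8-dimethoxy-2H-chromen-2-one | COc1cc2ccc(=O)oc2c(OC)c1OC[C@]1(C)[C@H]2CC[C@H](O)[C@@H](C)[C@]2(C)CC[C@@H]1C | intermediate
20 | 6,8-dimethoxy-7-{[(1S,2S,4aR,5S,8aS)-1,2,4a,5-tetramethyl-6-oxodecahydronaphthalen-1-yl]methoxy}-2H-chromen-2-one | COc1cc2ccc(=O)oc2c(OC)c1OC[C@]1(C)[C@H]2CCC(=O)[C@@H](C)[C@]2(C)CC[C@@H]1C | target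

Total step count: 12 steps.
Longest linear sequence: 12 steps (from 1 and 2 to 20; the route is fully linear).

Steps most likely to fail

Step 8. The cycloaddition may be too slow because the diene terminus that must bond carries a methyl group on its inside position. Lewis-acid-induced cationic oligomerisation could then compete, or the endo (trans-fusion) preference could erode. The fallback is an ionic Diels–Alder reaction and sets out from trienal 12. Treatment with 1,2-bis(trimethylsilyloxy)ethane and catalytic TMSOTf in CH2Cl2 at −78 °C should give the 1,3-dioxolane acetal of trienal 12 F1. On further exposure to TMSOTf or catalytic TfOH, F1 ionises to a 2-alkenyl-1,3-dioxolan-2-ylium cation, a far stronger dienophile, which should cyclise at low temperature with high endo selectivity to the 1,3-dioxolane acetal of aldehyde 13 F2. Buffered hydrolysis (pyridinium p-toluenesulfonate, wet acetone, rt) returns the route to aldehyde 13.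

Step 11. SN2 displacement at the neopentyl carbon by a hindered, weakly nucleophilic phenoxide may be too slow, which would allow decomposition or skeletal rearrangement of the triflate. The fallback forms the aryl–oxygen bond instead and builds the coumarin afterwards; it sets out from alcohol 15. Copper-catalysed O-arylation with commercial 4-bromo-3,5-dimethoxybenzaldehyde (copper iodide (CuI), 3,4,7,8-tetramethyl-1,10-phenanthroline, Cs2CO3, toluene, 110 °C) should give the aryl ether aldehyde F3. The formyl group is then masked in the flask as its lithium α-amino alkoxide (lithium N,N,N′-trimethylethylenediamide). Directed ortho-lithiation (n-BuLi), borylation (B(OMe)3) and oxidation (H2O2) should give the salicylaldehyde F4; the two ortho positions are equivalent. Wittig olefination with ethyl (triphenylphosphoranylidene)acetate in refluxing N,N-diethylaniline passes through the (Z)-cinnamate F5, which lactonises in the flask to coumarin 18, where the route is rejoined.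

Step 6. The cross-metathesis may stall or lose selectivity through homodimerisation of the terminal alkene, deactivation of the catalyst by the alkenyl iodide, or incomplete E control. The fallback sets out from iodide 10. Lemieux–Johnson cleavage of the terminal alkene (OsO4 cat., NaIO4, 2,6-lutidine, dioxane/water) should give the aldehyde F6, the electron-poor alkenyl iodide being left untouched. Wittig olefination with 2-(triphenylphosphoranylidene)propanal (toluene, 80 °C) should then give (E)-enal 11, where the route is rejoined.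

Further compounds
F1 | step 8 | 1,3-dioxolane acetal of trienal 12 | C1(OCCO1)/C(C)=C/CC[C@H](O[Si](CC)(CC)CC)[C@@H](C)/C(C)=C/C=C/C
F2 | step 8 | 1,3-dioxolane acetal of aldehyde 13 | C1(OCCO1)[C@]1(C)[C@H]2CC[C@H](O[Si](CC)(CC)CC)[C@@H](C)[C@]2(C)C=C[C@@H]1C
F3 | step 11 | 3,5-dimethoxy-4-{[(1S,2S,4aR,5S,6S,8aS)-1,2,4a,5-tetramethyl-6-(triethylsilyloxy)decahydronaphthalen-1-yl]methoxy}benzaldehyde | O=Cc1cc(OC)c(OC[C@]2(C)[C@H]3CC[C@H](O[Si](CC)(CC)CC)[C@@H](C)[C@]3(C)CC[C@@H]2C)c(OC)c1
F4 | step 11 | 2-hydroxy-3,5-dimethoxy-4-{[(1S,2S,4aR,5S,6S,8aS)-1,2,4a,5-tetramethyl-6-(triethylsilyloxy)decahydronaphthalen-1-yl]methoxy}benzaldehyde | O=Cc1cc(OC)c(OC[C@]2(C)[C@H]3CC[C@H](O[Si](CC)(CC)CC)[C@@H](C)[C@]3(C)CC[C@@H]2C)c(OC)c1O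
F5 | step 11 | ethyl (2Z)-3-(2-hydroxy-3,5-dimethoxy-4-{[(1S,2S,4aR,5S,6S,8aS)-1,2,4a,5-tetramethyl-6-(triethylsilyloxy)decahydronaphthalen-1-yl]methoxy}phenyl)prop-2-enoate | CCOC(=O)/C=C\c1cc(OC)c(OC[C@]2(C)[C@H]3CC[C@H](O[Si](CC)(CC)CC)[C@@H](C)[C@]3(C)CC[C@@H]2C)c(OC)c1O
F6 | step 6 | (4S,5S,6E)-7-iodo-5,6-dimethyl-4-(triethylsilyloxy)hept-6-enal | O=CCC[C@H](O[Si](CC)(CC)CC)[C@@H](C)/C(C)=C/I
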